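Ring B of the target (C5–C10, labdane numbering) is a cyclohexene that shares the C5–C10 fusion bond with ring A, so a retro-[4+2] across C5–C10 and C6–C7 opens both rings at once. The forward key step is an amine-catalysed asymmetric intramolecular Diels–Alder reaction of an acyclic trienal: an enal (C5=C6) tied by the C1–C4 gem-dimethyl tether to a 2-acetoxy-1,3-diene (C7=C8–C9=C10) whose fully substituted terminus C10 carries the future angular methyl. One operation builds the trans-decalin with the C10 quaternary centre and C5. The enol acetate then gives the C8 ketone (C9 set thermodynamically), whose C7 enol triflate is carbonylated to the acid; the activating formyl group is removed by decarbonylation.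

Key step: step 12

Remark: atoms are numbered as in labdanes (decalin C1–C10, side chain C11–C16, carboxyl C17, angular methyl C20). Compound 10 is racemic at a centre that step 8 removes.

Step 1
Reactants: 1 tert-butyl(but-3-yn-1-yloxy)dimethylsilane
Product: 2 (E)-5-[(tert-butyldimethylsilyl)oxy]-3-methylpent-2-en-1-ol
Conditions: Me3Al, Cp2ZrCl2 (0.25 equiv), CH2Cl2, 0 °C to rt; then n-BuLi, THF, −78 °C; (CH2O)n, −78 °C to rt
Reagents that add atoms: trimethylaluminium C[Al](C)C; paraformaldehyde (as formaldehyde) C=O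
Why: Negishi carboalumination adds methyl and aluminium syn across the terminal alkyne with the metal on the terminal carbon, and hydroxymethylation of the alanate with retention should fix the E trisubstituted alkene.

Step 2
Reactants: 2 (E)-5-[(tert-butyldimethylsilyl)oxy]-3-methylpent-2-en-1-ol
Product: 3 (E)-1-(tert-butyldiphenylsilyloxy)-5-(tert-butyldimethylsilyloxy)-3-methylpent-2-ene
Conditions: TBDPSCl, imidazole, DMF, rt
Reagents that add atoms: tert-butylchlorodiphenylsilane CC(C)(C)[Si](Cl)(c1ccccc1)c1ccccc1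
Why: Standard silylation of the primary allylic alcohol with the robust TBDPS group, which has to last until step 17.

Step 3
Reactants: 3 (E)-1-(tert-butyldiphenylsilyloxy)-5-(tert-butyldimethylsilyloxy)-3-methylpent-2-ene
Product: 4 (E)-5-(tert-butyldiphenylsilyloxy)-3-methylpent-3-en-1-ol
Conditions: PPTS (cat.), MeOH, rt
Reagents that add atoms: none
Why: Mild acid-catalysed methanolysis removes a primary TBS ether much faster than the bulkier primary TBDPS ether (selective desilylation).

Step 4
Reactants: 4 (E)-5-(tert-butyldiphenylsilyloxy)-3-methylpent-3-en-1-ol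
Product: 5 (E)-tert-butyl[(5-iodo-3-methylpent-2-en-1-yl)oxy]diphenylsilane
Conditions: I2, PPh3, imidazole, CH2Cl2, 0 °C
Reagents that add atoms: iodine II
Why: Appel-type iodination converts the primary homoallylic alcohol into the iodide by SN2 displacement of the alkoxyphosphonium ion under buffered conditions that spare the allylic silyl ether.

Step 5
Reactants: 6 2,2-dimethylpent-4-enal
Product: 7 (E)-4,4-dimethylhepta-2,6-dienal
Conditions: Ph3P=CHCHO, toluene, 90 °C
Reagents that add atoms: (triphenylphosphoranylidene)acetaldehyde O=CC=P(c1ccccc1)(c1ccccc1)c1ccccc1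
Why: Wittig reaction of the non-enolisable aldehyde with the stabilised formyl ylide should give the E enal, the terminal alkene being inert.

Step 6
Reactants: 7 (E)-4,4-dimethylhepta-2,6-dienal
Product: 8 (E)-7,7-dimethoxy-4,4-dimethylhepta-1,5-diene
Conditions: HC(OMe)3, PPTS (cat.), MeOH, rt
Reagents that add atoms: trimethyl orthoformate COC(OC)OC
Why: Acid-catalysed acetalisation masks the enal as a base-stable dimethyl acetal that should survive the hydroboration, Grignard and amide-base steps, with the E alkene retained.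

Step 7
Reactants: 9 methyl acetoacetate; 5 (E)-tert-butyl[(5-iodo-3-methylpent-2-en-1-yl)oxy]diphenylsilane
Product: 10 methyl (E)-2-acetyl-7-(tert-butyldiphenylsilyloxy)-5-methylhept-5-enoate
Conditions: NaH, THF/DMF, 0 to 50 °C
Reagents that add atoms: none
Why: Acetoacetic ester C-alkylation of the soft sodium enolate by the primary iodide should favour SN2 over elimination; the new stereocentre is racemic and disappears in step 8.

Step 8
Reactants: 10 methyl (E)-2-acetyl-7-(tert-butyldiphenylsilyloxy)-5-methylhept-5-enoate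
Product: 11 methyl (2E,5E)-7-(tert-butyldiphenylsilyloxy)-5-methyl-2-[1-(tosyloxy)ethylidene]hept-5-enoate
Conditions: TsCl, Me2N(CH2)6NMe2, MeCN, 0 °C
Reagents that add atoms: p-toluenesulfonyl chloride Cc1ccc(S(Cl)(=O)=O)cc1
Why: Enol tosylation of an α-substituted β-keto ester with TsCl and a tertiary diamine under non-chelating conditions is known to give the E enol tosylate (tosyloxy trans to the ester), the geometry that later places the tether on the outside of the diene.

Step 9
Reactants: 8 (E)-7,7-dimethoxy-4,4-dimethylhepta-1,5-diene; 11 methyl (2E,5E)-7-(tert-butyldiphenylsilyloxy)-5-methyl-2-[1-(tosyloxy)ethylidene]hept-5-enoate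
Product: 13 methyl (2E,8E)-2-[(E)-5-(tert-butyldiphenylsilyloxy)-3-methylpent-3-enyl]-10,10-dimethoxy-3,7,7-trimethyldeca-2,8-dienoate, via B-alkyl-9-BBN 12 (not isolated)
Conditions: 8, 9-BBN-H, THF, rt; then 11, Pd(OAc)2 (5 mol %), SPhos (10 mol %), K3PO4 (aq), THF, 60 °C
Reagents that add atoms: none
Why: Chemoselective anti-Markovnikov hydroboration of the monosubstituted alkene is followed by a B-alkyl Suzuki–Miyaura coupling that replaces the tosyloxy group with retention, so the tether should end trans to the ester on the tetrasubstituted alkene.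

Step 10
Reactants: 13 methyl (2E,8E)-2-[(E)-5-(tert-butyldiphenylsilyloxy)-3-methylpent-3-enyl]-10,10-dimethoxy-3,7,7-trimethyldeca-2,8-dienoate
Product: 15 (3E,9E)-3-[(E)-5-(tert-butyldiphenylsilyloxy)-3-methylpent-3-enyl]-11,11-dimethoxy-4,8,8-trimethylundeca-3,9-dien-2-one, via Weinreb amide 14 (not isolated)
Conditions: MeNHOMe·HCl, i-PrMgCl, THF, −20 to 0 °C; then MeMgBr, 0 °C; aq NH4Cl
Reagents that add atoms: methylmagnesium bromide C[Mg]Br; N,O-dimethylhydroxylamine hydrochloride CNOC.Cl (its atoms stay only in 14)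
Why: The magnesium amide converts the hindered ester into the Weinreb amide, whose chelated tetrahedral adduct with MeMgBr collapses only on work-up, so the methyl ketone should form without over-addition and without touching the acetal or the alkene geometry.

Step 11
Reactants: 15 (3E,9E)-3-[(E)-5-(tert-butyldiphenylsilyloxy)-3-methylpent-3-enyl]-11,11-dimethoxy-4,8,8-trimethylundeca-3,9-dien-2-one
Product: 17 (3E,9E)-3-[(E)-5-(tert-butyldiphenylsilyloxy)-3-methylpent-3-enyl]-4,8,8-trimethyl-11-oxoundeca-1,3,9-trien-2-yl acetate, via dienyl acetate dimethyl acetal 16 (not isolated)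
Conditions: LiN(i-Pr)2, THF, −78 °C; Ac2O, −78 to 0 °C; then 1 M HCl/THF, 0 °C
Reagents that add atoms: acetic anhydride CC(=O)OC(C)=O; water O
Why: Kinetic deprotonation of the ketone methyl group and O-acetylation of the cross-conjugated lithium dienolate give the 2-acetoxy-1,3-diene, and brief aqueous acid hydrolyses the very labile unsaturated acetal while the enol acetate and silyl ether survive.

Step 12
Reactants: 17 (3E,9E)-3-[(E)-5-(tert-butyldiphenylsilyloxy)-3-methylpent-3-enyl]-4,8,8-trimethyl-11-oxoundeca-1,3,9-trien-2-yl acetate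
Product: 18 (5S,6S,10S)-6-formyl-15-(tert-butyldiphenylsilyloxy)-17-norlabda-8,13E-dien-8-yl acetate (trans-fused; 5α-H, 10β-CH3, 6α-CHO)
Conditions: (2S,5S)-5-benzyl-2-tert-butyl-3-methylimidazolidin-4-one·CF3SO3H (20 mol %), MeCN/H2O (98:2), 0 °C to rt
Reagents that add atoms: none
Why: Condensation of the enal with the imidazolidinone gives an (E)-iminium ion whose lowered LUMO undergoes a concerted, asynchronous [4+2] cycloaddition with the tethered 2-acetoxydiene (C5–C10 bonding leading, C6–C7 following) before hydrolysis returns the catalyst; the closest known reaction type is the imidazolidinone-catalysed type 1 intramolecular Diels–Alder reaction of 2,7,9-trienals to trans-decalins. Ring B closes as the cyclohexene of the [4+2], suprafacial on both partners, and ring A closes in the fused mode as the six-membered ring that holds the four-carbon tether in a chair. C5 is set by the catalyst, whose benzyl group screens one face of the iminium so that the diene adds to the exposed face of C5=C6, which by the accepted shielding model corresponds to 5S. C10 is set relative to C5 by the endo transition state (formyl under the diene, tether anti) together with the diene geometry (tether outside, methyl inside), which gives the trans ring fusion with the angular methyl anti to H-5, while C6 follows from the E enal and is erased in step 13. The step needs endo over exo selectivity and enough reactivity at a hindered bond (C5 next to the C4 gem-dimethyl group, C10 fully substituted); the first is favoured by iminium activation and the chair tether, the second by the electron-rich tetrasubstituted diene terminus, the intramolecular setting and the lack of γ-hydrogens in the enal, which rules out a dienamine drain. The enol acetate is chosen as the diene oxygen substituent because it should survive the aqueous acidic medium.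

Step 13
Reactants: 18 (5S,6S,10S)-6-formyl-15-(tert-butyldiphenylsilyloxy)-17-norlabda-8,13E-dien-8-yl acetate
Product: 19 (5S,10S)-15-(tert-butyldiphenylsilyloxy)-17-norlabda-8,13E-dien-8-yl acetate
Conditions: RhCl(PPh3)3 (1.1 equiv), toluene, 110 °C
Reagents that add atoms: none
Why: Tsuji–Wilkinson decarbonylation (oxidative addition of the formyl C–H bond to monovalent rhodium, CO extrusion, reductive elimination) removes the activating formyl group and leaves C6 as CH2, the enol acetate, alkenes and silyl ether being inert.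

Step 14
Reactants: 19 (5S,10S)-15-(tert-butyldiphenylsilyloxy)-17-norlabda-8,13E-dien-8-yl acetate
Product: 20 (5S,9R,10S)-15-(tert-butyldiphenylsilyloxy)-17-norlabd-13E-en-8-one
Conditions: K2CO3, MeOH, rt
Reagents that add atoms: none
Why: Base-catalysed methanolysis of the enol acetate releases the C8 ketone, and under these equilibrating conditions C9 should settle with the side chain equatorial (9R, H-9 α), which is also the outcome of axial protonation of the enolate anti to the angular methyl.

Step 15
Reactants: 20 (5S,9R,10S)-15-(tert-butyldiphenylsilyloxy)-17-norlabd-13E-en-8-one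
Product: 21 (5S,9R,10S)-15-(tert-butyldiphenylsilyloxy)-17-norlabda-7,13E-dien-8-yl trifluoromethanesulfonate
Conditions: KN(SiMe3)2, THF, −78 °C; PhNTf2, −78 to 0 °C
Reagents that add atoms: N-phenylbis(trifluoromethanesulfonimide) O=S(=O)(N(c1ccccc1)S(=O)(=O)C(F)(F)F)C(F)(F)F
Why: Kinetic deprotonation by the bulky amide base occurs at the unhindered C7 methylene and not at the tertiary C9–H beside the quaternary carbon, and O-triflation fixes the C7=C8 enol triflate without epimerising C9.

Step 16
Reactants: 21 (5S,9R,10S)-15-(tert-butyldiphenylsilyloxy)-17-norlabda-7,13E-dien-8-yl trifluoromethanesulfonate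
Product: 22 (5S,9R,10S)-15-(tert-butyldiphenylsilyloxy)labda-7,13E-dien-17-oic acid
Conditions: Pd(OAc)2 (5 mol %), dppf, CO (1 atm), Et3N, DMF/H2O, 60 °C
Reagents that add atoms: carbon monoxide [C-]#[O+]; water O
Why: Palladium-catalysed hydroxycarbonylation of the enol triflate (oxidative addition to zerovalent palladium, CO insertion, hydrolysis of the acylpalladium species) puts the C17 carboxyl group on C8 with the double bond fixed at C7=C8; the silyl ether is carried here because an allylic acetate would ionise.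

Step 17
Reactants: 22 (5S,9R,10S)-15-(tert-butyldiphenylsilyloxy)labda-7,13E-dien-17-oic acid
Product: 23 (5S,9R,10S)-15-hydroxylabda-7,13E-dien-17-oic acid
Conditions: Bu4NF (excess), THF, rt; acidic work-up
Reagents that add atoms: none
Why: Fluoride cleaves the Si–O bond of the TBDPS ether to free the primary allylic alcohol, the carboxylic acid being only deprotonated and recovered on work-up.

Step 18
Reactants: 23 (5S,9R,10S)-15-hydroxylabda-7,13E-dien-17-oic acid
Product: 24 (5S,9R,10S)-15-acetoxylabda-7,13E-dien-17-oic acid (target)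
Conditions: Ac2O, pyridine, DMAP (cat.), CH2Cl2, 0 °C to rt; aq NaHCO3, then dilute HCl
Reagents that add atoms: acetic anhydride CC(=O)OC(C)=O
Why: DMAP-catalysed acetylation of the primary alcohol; any mixed anhydride formed at the hindered carboxylic acid is hydrolysed in the bicarbonate work-up, so the acetoxy acid should result.

Compound list
1 | tert-butyl(but-3-yn-1-yloxy)dimethylsilane | C#CCCO[Si](C)(C)C(C)(C)C | starting material
2 | (E)-5-[(tert-butyldimethylsilyl)oxy]-3-methylpent-2-en-1-ol | C/C(CCO[Si](C)(C)C(C)(C)C)=C\CO | intermediate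
3 | (E)-1-(tert-butyldiphenylsilyloxy)-5-(tert-butyldimethylsilyloxy)-3-methylpent-2-ene | C/C(CCO[Si](C)(C)C(C)(C)C)=C\CO[Si](c1ccccc1)(c1ccccc1)C(C)(C)C | intermediate
4 | (E)-5-(tert-butyldiphenylsilyloxy)-3-methylpent-3-en-1-ol | C/C(CCO)=C\CO[Si](c1ccccc1)(c1ccccc1)C(C)(C)C | intermediate
5 | (E)-tert-butyl[(5-iodo-3-methylpent-2-en-1-yl)oxy]diphenylsilane | C/C(CCI)=C\CO[Si](c1ccccc1)(c1ccccc1)C(C)(C)C | intermediate
6 | 2,2-dimethylpent-4-enal | C=CCC(C)(C)C=O | starting material
7 | (E)-4,4-dimethylhepta-2,6-dienal | C=CCC(C)(C)/C=C/C=O | intermediate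
8 | (E)-7,7-dimethoxy-4,4-dimethylhepta-1,5-diene | C=CCC(C)(C)/C=C/C(OC)OC | intermediate
9 | methyl acetoacetate | CC(=O)CC(=O)OC | starting material
10 | methyl (E)-2-acetyl-7-(tert-butyldiphenylsilyloxy)-5-methylhept-5-enoate (racemic at C2) | CC(=O)C(CC/C(C)=C/CO[Si](c1ccccc1)(c1ccccc1)C(C)(C)C)C(=O)OC | intermediate
11 | methyl (2E,5E)-7-(tert-butyldiphenylsilyloxy)-5-methyl-2-[1-(tosyloxy)ethylidene]hept-5-enoate (tosyloxy trans to the ester) | C/C(OS(=O)(=O)c1ccc(C)cc1)=C(/CC/C(C)=C/CO[Si](c1ccccc1)(c1ccccc1)C(C)(C)C)C(=O)OC | intermediate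
12 | 9-[(E)-7,7-dimethoxy-4,4-dimethylhept-5-en-1-yl]-9-borabicyclo[3.3.1]nonane | COC(OC)/C=C/C(C)(C)CCCB1C2CCCC1CCC2 | intermediate
13 | methyl (2E,8E)-2-[(E)-5-(tert-butyldiphenylsilyloxy)-3-methylpent-3-enyl]-10,10-dimethoxy-3,7,7-trimethyldeca-2,8-dienoate | C/C(CCCC(C)(C)/C=C/C(OC)OC)=C(/CC/C(C)=C/CO[Si](c1ccccc1)(c1ccccc1)C(C)(C)C)C(=O)OC | intermediate
14 | (2E,8E)-2-[(E)-5-(tert-butyldiphenylsilyloxy)-3-methylpent-3-enyl]-N,10,10-trimethoxy-N,3,7,7-tetramethyldeca-2,8-dienamide | C/C(CCCC(C)(C)/C=C/C(OC)OC)=C(/CC/C(C)=C/CO[Si](c1ccccc1)(c1ccccc1)C(C)(C)C)C(=O)N(C)OC | intermediate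
15 | (3E,9E)-3-[(E)-5-(tert-butyldiphenylsilyloxy)-3-methylpent-3-enyl]-11,11-dimethoxy-4,8,8-trimethylundeca-3,9-dien-2-one | C/C(CCCC(C)(C)/C=C/C(OC)OC)=C(/CC/C(C)=C/CO[Si](c1ccccc1)(c1ccccc1)C(C)(C)C)C(C)=O | intermediate
16 | (3E,9E)-3-[(E)-5-(tert-butyldiphenylsilyloxy)-3-methylpent-3-enyl]-11,11-dimethoxy-4,8,8-trimethylundeca-1,3,9-trien-2-yl acetate | C=C(OC(C)=O)/C(CC/C(C)=C/CO[Si](c1ccccc1)(c1ccccc1)C(C)(C)C)=C(\C)CCCC(C)(C)/C=C/C(OC)OC | intermediate
17 | (3E,9E)-3-[(E)-5-(tert-butyldiphenylsilyloxy)-3-methylpent-3-enyl]-4,8,8-trimethyl-11-oxoundeca-1,3,9-trien-2-yl acetate | C=C(OC(C)=O)/C(CC/C(C)=C/CO[Si](c1ccccc1)(c1ccccc1)C(C)(C)C)=C(\C)CCCC(C)(C)/C=C/C=O | intermediate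
18 | (5S,6S,10S)-6-formyl-15-(tert-butyldiphenylsilyloxy)-17-norlabda-8,13E-dien-8-yl acetate | CC(=O)OC1=C(CC/C(C)=C/CO[Si](c3ccccc3)(c3ccccc3)C(C)(C)C)[C@@]2(C)CCCC(C)(C)[C@@H]2[C@@H](C=O)C1 | intermediate
19 | (5S,10S)-15-(tert-butyldiphenylsilyloxy)-17-norlabda-8,13E-dien-8-yl acetate | CC(=O)OC1=C(CC/C(C)=C/CO[Si](c3ccccc3)(c3ccccc3)C(C)(C)C)[C@@]2(C)CCCC(C)(C)[C@@H]2CC1 | intermediate
20 | (5S,9R,10S)-15-(tert-butyldiphenylsilyloxy)-17-norlabd-13E-en-8-one | CC(C)(C)[Si](c1ccccc1)(c1ccccc1)OC/C=C(\C)CC[C@H]1C(=O)CC[C@H]2C(C)(C)CCC[C@]12C | intermediate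
21 | (5S,9R,10S)-15-(tert-butyldiphenylsilyloxy)-17-norlabda-7,13E-dien-8-yl trifluoromethanesulfonate | CC(C)(C)[Si](c1ccccc1)(c1ccccc1)OC/C=C(\C)CC[C@H]1C(OS(=O)(=O)C(F)(F)F)=CC[C@H]2C(C)(C)CCC[C@]12C | intermediate
22 | (5S,9R,10S)-15-(tert-butyldiphenylsilyloxy)labda-7,13E-dien-17-oic acid | CC(C)(C)[Si](c1ccccc1)(c1ccccc1)OC/C=C(\C)CC[C@H]1C(C(=O)O)=CC[C@H]2C(C)(C)CCC[C@]12C | intermediate
23 | (5S,9R,10S)-15-hydroxylabda-7,13E-dien-17-oic acid | OC/C=C(\C)CC[C@H]1C(C(=O)O)=CC[C@H]2C(C)(C)CCC[C@]12C | intermediate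
24 | (5S,9R,10S)-15-acetoxylabda-7,13E-dien-17-oic acid | CC(=O)OC/C=C(\C)CC[C@H]1C(C(=O)O)=CC[C@H]2C(C)(C)CCC[C@]12C | target

Total step count: 18. Longest linear sequence: 16 steps (steps 1–4, then 7–18).

Steps most likely to fail

1. Step 12. The cycloaddition may be too slow at the congested C5–C10 bond under mild iminium activation, so that slow solvolysis of the enol acetate or erosion of endo and facial selectivity takes over. The fallback uses auxiliary control under strong Lewis-acid activation; it sets out from 17 and comes back to the route at 20. Pinnick oxidation of 17 (NaClO2, NaH2PO4, 2-methylbut-2-ene) would give the trienoic acid F1. Its pivalic mixed anhydride F2 (t-BuCOCl, Et3N) would acylate (S)-4-benzyloxazolidin-2-one (LiCl, Et3N) to the N-enoyl oxazolidinone F3. Me2AlCl (1.4 equiv, CH2Cl2, −30 °C) should then promote the endo intramolecular Diels–Alder reaction through the chelated s-cis imide, the diene adding anti to the benzyl group, to give the trans-fused imide F4. LiOH/H2O2 would cleave both the auxiliary and the enol acetate to the keto acid F5 (C9 equilibrated). Barton decarboxylation through the thiohydroxamate ester F6 (t-BuSH, hν) would then give 20.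

2. Step 9. Oxidative addition and transmetalation at the fully substituted enol tosylate may be slow, which would let addition–elimination scramble the alkene geometry or the alkylborane undergo β-hydride elimination. The fallback builds the tetrasubstituted alkene by alkyne carbometalation; it sets out from 8 (and uses 5) and comes back at 13. Hydroboration of 8 as in step 9 (to 12) and iodinolysis (I2, NaOMe) would give the iodide F7. Lithium–iodine exchange (t-BuLi) and CuBr·SMe2 in one flask would give the alkylcopper reagent F8, which should add syn to methyl but-2-ynoate at −78 °C. Iodine quench of the alkenylcopper would give the (Z)-α-iodo enoate F9 with the tether cis to iodine. Negishi coupling of F9 with the alkylzinc iodide F10 (from 5 and zinc dust, LiCl) under PdCl2(dppf) would give 13 with retention.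

3. Step 13. Decarbonylation of the hindered secondary aldehyde may stall, or the alkylrhodium intermediate may divert through β-hydride elimination to an olefin. The fallback is a radical decarboxylation; it sets out from 18 and comes back at 19. Pinnick oxidation would give the acid F11, and Barton decarboxylation through the thiohydroxamate ester F12 (t-BuSH, hν) would give 19.

Further compounds
F1 | step 12 | (2E,8E)-10-acetoxy-9-[(E)-5-(tert-butyldiphenylsilyloxy)-3-methylpent-3-enyl]-4,4,8-trimethylundeca-2,8,10-trienoic acid | C=C(OC(C)=O)/C(CC/C(C)=C/CO[Si](c1ccccc1)(c1ccccc1)C(C)(C)C)=C(\C)CCCC(C)(C)/C=C/C(=O)O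
F2 | step 12 | mixed anhydride of F1 and pivalic acid | C=C(OC(C)=O)/C(CC/C(C)=C/CO[Si](c1ccccc1)(c1ccccc1)C(C)(C)C)=C(\C)CCCC(C)(C)/C=C/C(=O)OC(=O)C(C)(C)C
F3 | step 12 | (S)-4-benzyl-3-[(2E,8E)-10-acetoxy-9-[(E)-5-(tert-butyldiphenylsilyloxy)-3-methylpent-3-enyl]-4,4,8-trimethylundeca-2,8,10-trienoyl]oxazolidin-2-one | C=C(OC(C)=O)/C(CC/C(C)=C/CO[Si](c1ccccc1)(c1ccccc1)C(C)(C)C)=C(\C)CCCC(C)(C)/C=C/C(=O)N1C(=O)OC[C@@H]1Cc1ccccc1
F4 | step 12 | (5S,6S,10S)-6-[(S)-4-benzyl-2-oxooxazolidine-3-carbonyl]-15-(tert-butyldiphenylsilyloxy)-17-norlabda-8,13E-dien-8-yl acetate | CC(=O)OC1=C(CC/C(C)=C/CO[Si](c3ccccc3)(c3ccccc3)C(C)(C)C)[C@@]2(C)CCCC(C)(C)[C@@H]2[C@@H](C(=O)N2C(=O)OC[C@@H]2Cc2ccccc2)C1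
F5 | step 12 | (5S,6S,9R,10S)-15-(tert-butyldiphenylsilyloxy)-8-oxo-17-norlabd-13E-ene-6-carboxylic acid | CC(C)(C)[Si](c1ccccc1)(c1ccccc1)OC/C=C(\C)CC[C@H]1C(=O)C[C@H](C(=O)O)[C@H]2C(C)(C)CCC[C@]12C
F6 | step 12 | 2-thioxopyridin-1(2H)-yl ester of F5 | CC(C)(C)[Si](c1ccccc1)(c1ccccc1)OC/C=C(\C)CC[C@H]1C(=O)C[C@H](C(=O)ON3C=CC=CC3=S)[C@H]2C(C)(C)CCC[C@]12C
F7 | step 9 | (E)-7-iodo-1,1-dimethoxy-4,4-dimethylhept-2-ene | COC(OC)/C=C/C(C)(C)CCCI
F8 | step 9 | [(E)-7,7-dimethoxy-4,4-dimethylhept-5-en-1-yl]copper | COC(OC)/C=C/C(C)(C)CCC[Cu]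
F9 | step 9 | methyl (2Z,8E)-2-iodo-10,10-dimethoxy-3,7,7-trimethyldeca-2,8-dienoate | C/C(CCCC(C)(C)/C=C/C(OC)OC)=C(/I)C(=O)OC
F10 | step 9 | [(E)-5-(tert-butyldiphenylsilyloxy)-3-methylpent-3-en-1-yl]zinc iodide | C/C(CC[Zn]I)=C\CO[Si](c1ccccc1)(c1ccccc1)C(C)(C)C
F11 | step 13 | (5S,6S,10S)-8-acetoxy-15-(tert-butyldiphenylsilyloxy)-17-norlabda-8,13E-diene-6-carboxylic acid | CC(=O)OC1=C(CC/C(C)=C/CO[Si](c3ccccc3)(c3ccccc3)C(C)(C)C)[C@@]2(C)CCCC(C)(C)[C@@H]2[C@@H](C(=O)O)C1
F12 | step 13 | 2-thioxopyridin-1(2H)-yl ester of F11 | CC(=O)OC1=C(CC/C(C)=C/CO[Si](c3ccccc3)(c3ccccc3)C(C)(C)C)[C@@]2(C)CCCC(C)(C)[C@@H]2[C@@H](C(=O)ON3C=CC=CC3=S)C1
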